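Each ring C is cut at its C2–C3 bond, which joins the acetyl-derived C3 to the ring-B-bearing C2. The route exploits the fact that O1 is the phenolic oxygen on C8a, directly beside the C8–C8'' axis and ortho to the acetyl-bearing C4a. This oxygen first carries the aroyl group as an ester, then passes it to the acetyl carbon. One base treatment of the symmetric biaryl bis(4-benzyloxybenzoate) 8 forms both C2–C3 bonds and frees both C8a hydroxyls, so only 8,8''-closure is possible. All six spectator oxygens are benzyl ethers, because the late-set, ring-opening-prone C2 stereocentre tolerates neutral hydrogenolysis but not BBr3.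

Key step: step 7

Remark on the axis: the target string fixes only C2 (S). The C8–C8'' axis has four ortho oxygen substituents and should rotate slowly, but it is undefined, so the biaryl is carried as the axial racemate and the product is (2S)-material as both axial diastereomers, separable at 12 or 13 if one is wanted.

Remark on the ligand: the NHC antipode written in step 9 is assumed to add hydrogen to the Re face of C2. Both antipodes come from commercial 1-(1-naphthyl)ethylamine, and the sense is to be checked on a monomeric flavone before 10 is committed.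

Step 1
Reactants: 1 2',4',6'-trihydroxyacetophenone
Product: 2 4',6'-bis(benzyloxy)-2'-hydroxyacetophenone
Conditions: BnBr (2.1 equiv), K2CO3 (2.2 equiv), DMF, rt to 60 °C
Reagents that add atoms: benzyl bromide, BrCc1ccccc1
Why: Williamson etherification in which the 4'-hydroxyl and one of the two equivalent ortho hydroxyls react, whereas the last ortho hydroxyl is tied up in a hydrogen bond to the acetyl oxygen and stays free as long as the halide is limited to two equivalents.

Step 2
Reactants: 2 4',6'-bis(benzyloxy)-2'-hydroxyacetophenone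
Product: 3 4',6'-bis(benzyloxy)-2'-hydroxy-3'-iodoacetophenone
Conditions: NIS (1.0 equiv), TFA (cat.), MeCN/CH2Cl2, 0 °C to rt, dark
Reagents that add atoms: N-iodosuccinimide, O=C1CCC(=O)N1I
Why: Electrophilic aromatic iodination that should go to C3' because this site is ortho to the free phenol, the strongest donor on the ring, and is less crowded than C5', which lies between two benzyloxy groups; the same preference is established for the 4',6'-dimethyl ether.

Step 3
Reactants: 3 4',6'-bis(benzyloxy)-2'-hydroxy-3'-iodoacetophenone
Product: 4 4',6'-bis(benzyloxy)-3'-iodo-2'-(methoxymethoxy)acetophenone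
Conditions: NaH (1.1 equiv), MOMCl (1.2 equiv), DMF, 0 °C
Reagents that add atoms: chloromethyl methyl ether, COCCl
Why: O-alkylation of the sodium phenoxide (Williamson type) masks the acidic hydroxyl, which would otherwise quench the arylcopper species or undergo O-arylation in step 4, as an acetal that can later be removed without touching the benzyl ethers.

Step 4
Reactants: 4 4',6'-bis(benzyloxy)-3'-iodo-2'-(methoxymethoxy)acetophenone (two molecules)
Product: 5 3,3'-diacetyl-4,4',6,6'-tetrakis(benzyloxy)-2,2'-bis(methoxymethoxy)biphenyl (axis racemic)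
Conditions: activated Cu powder (8 equiv), DMF, 150 °C, Ar
Reagents that add atoms: none
Why: Classical Ullmann reductive homocoupling, in which zerovalent copper inserts into the C–I bond and the arylcopper formed couples with a second aryl iodide, is the established way to tetra-ortho-oxygenated biaryls, can give only the symmetric C3'–C3' dimer, and leaves ketone, acetal and benzyl ethers alone.

Step 5
Reactants: 5 3,3'-diacetyl-4,4',6,6'-tetrakis(benzyloxy)-2,2'-bis(methoxymethoxy)biphenyl
Product: 6 3,3'-diacetyl-4,4',6,6'-tetrakis(benzyloxy)biphenyl-2,2'-diol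
Conditions: conc. HCl (cat.), MeOH/THF, 50 °C
Reagents that add atoms: none
Why: Acid-catalysed acetal cleavage (transacetalisation to methanol) removes both MOM groups, helped by the hydrogen bond that each released phenol forms to its acetyl group, under conditions far too mild to cleave aryl benzyl ethers.

Step 6
Reactants: 6 3,3'-diacetyl-4,4',6,6'-tetrakis(benzyloxy)biphenyl-2,2'-diol; 7 4-(benzyloxy)benzoyl chloride (two molecules)
Product: 8 3,3'-diacetyl-4,4',6,6'-tetrakis(benzyloxy)biphenyl-2,2'-diyl bis[4-(benzyloxy)benzoate]
Conditions: 7 (3 equiv), Et3N, DMAP (0.3 equiv), CH2Cl2, 0 °C to reflux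
Reagents that add atoms: 4-(benzyloxy)benzoyl chloride (compound 7), O=C(Cl)c1ccc(OCc2ccccc2)cc1
Why: DMAP-catalysed O-acylation (nucleophilic catalysis through the acylpyridinium salt) overcomes the hydrogen bonding and crowding of the two phenols, and the amine bases are too weak to enolise the methyl ketones, so the aroyl groups stay on oxygen until step 7.

Step 7
Reactants: 8 3,3'-diacetyl-4,4',6,6'-tetrakis(benzyloxy)biphenyl-2,2'-diyl bis[4-(benzyloxy)benzoate]
Product: 9 1,1'-[4,4',6,6'-tetrakis(benzyloxy)-2,2'-dihydroxybiphenyl-3,3'-diyl]bis{3-[4-(benzyloxy)phenyl]propane-1,3-dione}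
Conditions: LiN(SiMe3)2 (6 equiv), THF, −78 °C to rt; then 1 M HCl, 0 °C
Reagents that add atoms: none
Why: LiN(SiMe3)2 turns each acetyl group into its lithium enolate, whose carbon adds to the carbonyl of the aryl ester on the adjacent ring position through a six-membered array (enolate C, ketone C, C3, C2, ester O, ester C), and the cyclic hemiketal alkoxide then expels the C2 phenoxide, so the aroyl group moves from oxygen to carbon and the new C–C bond is the future C2–C3 bond of ring C. This is the Baker–Venkataraman rearrangement (an intramolecular Claisen condensation) of 2-aroyloxyacetophenones, run here twice on one twofold-symmetric molecule. No ring is closed, since the six-membered adduct is only transient, and no stereocentre is formed, the axis staying racemic. The step needs C-acylation within each half to outrun ester cleavage by outside nucleophiles and needs both halves to react: the bulky amide base does not attack the esters, the proximity of enolate and ester makes the transfer fast, and the excess base converts each product into its chelated diketone enolate and phenoxide, which pulls both transfers to completion. An aroyl exchange between the two oxygens at the axis, or an attack across the axis, would lead to the same product because the two halves are alike. The benzyl ethers on O4 and O6 cannot move, so only the oxygen next to the axis is unmasked and the later ring closure can give nothing but the 8,8''-linkage.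

Step 8
Reactants: 9 1,1'-[4,4',6,6'-tetrakis(benzyloxy)-2,2'-dihydroxybiphenyl-3,3'-diyl]bis{3-[4-(benzyloxy)phenyl]propane-1,3-dione}
Product: 10 5,5'',7,7''-tetrakis(benzyloxy)-2,2''-bis[4-(benzyloxy)phenyl]-8,8''-bi(4H-chromen-4-one) (hexa-O-benzylcupressuflavone; axis racemic)
Conditions: p-TsOH·H2O (0.3 equiv), toluene, 100 °C, Dean–Stark trap
Reagents that add atoms: none
Why: Acid-catalysed cyclodehydration of o-hydroxyaryl 1,3-diketones to flavones, in which each free C8a hydroxyl adds to its aroyl carbonyl and the 2-hydroxyflavanone hemiketal loses water, can use only that hydroxyl because the C5 oxygen is benzylated, and a sulfonic acid in toluene is mild enough for aryl benzyl ethers.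

Step 9
Reactants: 10 hexa-O-benzylcupressuflavone
Product: 12 (2S)-5,7-bis(benzyloxy)-2-[4-(benzyloxy)phenyl]-8-{5,7-bis(benzyloxy)-2-[4-(benzyloxy)phenyl]-4-oxo-4H-chromen-8-yl}chroman-4-one, via over-reduced flavan-4-ol 11 (not isolated)
Conditions: [Ru(cod)(2-methylallyl)2] (5 mol %), (R,R)-SINpEt·HBF4 (10 mol %), KOtBu (15 mol %), n-hexane, 70 °C (catalyst formation); then 10, toluene, H2 (100 bar), 25 °C, stopped near half conversion; then crude material, Dess–Martin periodinane, pyridine, CH2Cl2, 0 °C to rt
Reagents that add atoms: none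
Why: Ru–NHC-catalysed asymmetric hydrogenation of the flavone C2=C3 bond, in which the chiral carbene ligands shield one enone face so that hydrogen reaches the Re face of C2 (2S), is stopped at partial conversion because the two equivalent pyranones react statistically (recovered 10 is recycled), and the Dess–Martin oxidation returns any flavan-4-ol formed by further carbonyl reduction to the ketone without touching C2.

Step 10
Reactants: 12 (2S)-hexa-O-benzyl-2,3-dihydrocupressuflavone
Product: 13 (2S)-5,7-dihydroxy-8-[5,7-dihydroxy-2-(4-hydroxyphenyl)-4-oxo-4H-chromen-8-yl]-2-(4-hydroxyphenyl)chroman-4-one (target)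
Conditions: H2 (1 atm), 10% Pd/C, THF/MeOH, rt, stopped when the last benzyl ether is gone
Reagents that add atoms: none
Why: Catalytic hydrogenolysis of the six aryl benzyl ethers runs without acid, base or Lewis acid, so the retro-oxa-Michael ring opening that would racemise C2 is not triggered, and at 1 atm the remaining pyranone C2''=C3'' bond, both carbonyls and the C2–O1 bond should survive.

Compound list
1 | 2',4',6'-trihydroxyacetophenone | CC(=O)c1c(O)cc(O)cc1O | starting material
2 | 4',6'-bis(benzyloxy)-2'-hydroxyacetophenone | CC(=O)c1c(O)cc(OCc2ccccc2)cc1OCc1ccccc1 | intermediate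
3 | 4',6'-bis(benzyloxy)-2'-hydroxy-3'-iodoacetophenone | CC(=O)c1c(O)c(I)c(OCc2ccccc2)cc1OCc1ccccc1 | intermediate
4 | 4',6'-bis(benzyloxy)-3'-iodo-2'-(methoxymethoxy)acetophenone | CC(=O)c1c(OCOC)c(I)c(OCc2ccccc2)cc1OCc1ccccc1 | intermediate
5 | 3,3'-diacetyl-4,4',6,6'-tetrakis(benzyloxy)-2,2'-bis(methoxymethoxy)biphenyl | CC(=O)c1c(OCOC)c(c(OCc2ccccc2)cc1OCc1ccccc1)-c1c(OCOC)c(C(C)=O)c(OCc2ccccc2)cc1OCc1ccccc1 | intermediate
6 | 3,3'-diacetyl-4,4',6,6'-tetrakis(benzyloxy)biphenyl-2,2'-diol | CC(=O)c1c(O)c(c(OCc2ccccc2)cc1OCc1ccccc1)-c1c(O)c(C(C)=O)c(OCc2ccccc2)cc1OCc1ccccc1 | intermediate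
7 | 4-(benzyloxy)benzoyl chloride | O=C(Cl)c1ccc(OCc2ccccc2)cc1 | starting material
8 | 3,3'-diacetyl-4,4',6,6'-tetrakis(benzyloxy)biphenyl-2,2'-diyl bis[4-(benzyloxy)benzoate] | O=C(Oc1c(C(C)=O)c(OCc2ccccc2)cc(OCc2ccccc2)c1-c1c(OC(=O)c2ccc(OCc3ccccc3)cc2)c(C(C)=O)c(OCc2ccccc2)cc1OCc1ccccc1)c1ccc(OCc2ccccc2)cc1 | intermediate
9 | 1,1'-[4,4',6,6'-tetrakis(benzyloxy)-2,2'-dihydroxybiphenyl-3,3'-diyl]bis{3-[4-(benzyloxy)phenyl]propane-1,3-dione} | O=C(CC(=O)c1c(OCc2ccccc2)cc(OCc2ccccc2)c(c1O)-c1c(O)c(C(=O)CC(=O)c2ccc(OCc3ccccc3)cc2)c(OCc2ccccc2)cc1OCc1ccccc1)c1ccc(OCc2ccccc2)cc1 | intermediate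
10 | hexa-O-benzylcupressuflavone | O=c1cc(-c2ccc(OCc3ccccc3)cc2)oc2c1c(OCc1ccccc1)cc(OCc1ccccc1)c2-c1c(OCc2ccccc2)cc(OCc2ccccc2)c2c(=O)cc(-c3ccc(OCc4ccccc4)cc3)oc12 | intermediate
11 | (2S)-flavan-4-ol congener of 12 (C4 carbinol in place of the C4 ketone, C4 configuration not controlled) | OC1C[C@@H](c2ccc(OCc3ccccc3)cc2)Oc2c1c(OCc1ccccc1)cc(OCc1ccccc1)c2-c1c(OCc2ccccc2)cc(OCc2ccccc2)c2c(=O)cc(-c3ccc(OCc4ccccc4)cc3)oc12 | intermediate
12 | (2S)-hexa-O-benzyl-2,3-dihydrocupressuflavone | O=C1C[C@@H](c2ccc(OCc3ccccc3)cc2)Oc2c1c(OCc1ccccc1)cc(OCc1ccccc1)c2-c1c(OCc2ccccc2)cc(OCc2ccccc2)c2c(=O)cc(-c3ccc(OCc4ccccc4)cc3)oc12 | intermediate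
13 | (2S)-2,3-dihydrocupressuflavone | O=C1C[C@@H](c2ccc(O)cc2)Oc2c1c(O)cc(O)c2-c1c(O)cc(O)c2c(=O)cc(-c3ccc(O)cc3)oc12 | target

Total step count: 10. Longest linear sequence: 10 steps (1 to 13); 7 is bought.

Steps most likely to fail

Step 9. Several things may go wrong here:
- The second pyranone may be reduced about as fast as the first.
- Hydrogen uptake may be slow at a pyranone crowded by the C8 aryl group and the C5 benzyloxy group.
- Facial selectivity may erode in the axial enantiomer whose own bias opposes the catalyst.

The fallback sets out from 10. A non-stereoselective copper hydride 1,4-reduction gives the C2-racemic mono-flavanone F1; the conditions are Cu(OAc)2·H2O (cat.), 1,2-bis(diphenylphosphino)benzene, polymethylhydrosiloxane as the limiting reagent, t-BuOH and toluene. A kinetic resolution by asymmetric transfer hydrogenation follows ([Cp*RhCl((R,R)-TsDPEN)], HCO2H/Et3N, EtOAc). This catalyst forms 4R carbinols, and hydride addition to a flavanone gives the 2,4-cis alcohol. The 2R ketone is therefore the matched substrate and is converted into the (2R,4R)-flavan-4-ol F2. The slow-reacting 2S ketone is left behind, is separated by chromatography, and rejoins the route as 12.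

Step 7. The reaction may stall after the first aroyl transfer if the polyanion precipitates, and adventitious hydroxide may cleave the crowded aryl esters. The fallback sets out from 6. A twofold Claisen–Schmidt condensation with commercial 4-(benzyloxy)benzaldehyde (KOH, EtOH/THF, rt) gives the bis(2'-hydroxychalcone) F3. Its oxidative cyclisation (I2 cat., DMSO, 120 °C) closes both pyranones and comes back to the route at 10.

Step 4. Protodeiodination may compete, and C–C bond formation between two doubly ortho-substituted partners may be slow. The fallback sets out from 4. Half of the material is converted by Miyaura borylation (PdCl2(dppf), B2pin2, KOAc, dioxane, 90 °C) into the pinacol boronate F4. This is joined to the other half of 4 by Suzuki–Miyaura cross-coupling with a bulky biarylphosphine (Pd(OAc)2, SPhos, K3PO4, toluene, 100 °C) and comes back to the route at 5.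

Further compounds
F1 | step 9 | C2-racemic hexa-O-benzyl-2,3-dihydrocupressuflavone | O=C1CC(c2ccc(OCc3ccccc3)cc2)Oc2c1c(OCc1ccccc1)cc(OCc1ccccc1)c2-c1c(OCc2ccccc2)cc(OCc2ccccc2)c2c(=O)cc(-c3ccc(OCc4ccccc4)cc3)oc12
F2 | step 9 | (2R,4R)-flavan-4-ol from the 2R enantiomer of F1 | O[C@@H]1C[C@H](c2ccc(OCc3ccccc3)cc2)Oc2c1c(OCc1ccccc1)cc(OCc1ccccc1)c2-c1c(OCc2ccccc2)cc(OCc2ccccc2)c2c(=O)cc(-c3ccc(OCc4ccccc4)cc3)oc12
F3 | step 7 | (2E,2'E)-1,1'-[4,4',6,6'-tetrakis(benzyloxy)-2,2'-dihydroxybiphenyl-3,3'-diyl]bis{3-[4-(benzyloxy)phenyl]prop-2-en-1-one} | O=C(/C=C/c1ccc(OCc2ccccc2)cc1)c1c(OCc2ccccc2)cc(OCc2ccccc2)c(c1O)-c1c(O)c(C(=O)/C=C/c2ccc(OCc3ccccc3)cc2)c(OCc2ccccc2)cc1OCc1ccccc1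
F4 | step 4 | 4',6'-bis(benzyloxy)-2'-(methoxymethoxy)-3'-(4,4,5,5-tetramethyl-1,3,2-dioxaborolan-2-yl)acetophenone | CC(=O)c1c(OCOC)c(B2OC(C)(C)C(C)(C)O2)c(OCc2ccccc2)cc1OCc1ccccc1
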